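The pyranone ring (O1–C2–C3–C4–C4a–C8a) is taken apart at C4a–C4, C4–C3 and O1–C2. The C4 carbonyl then comes from carbon monoxide, C3/C2/C1'/C2' and the tail from one homopropargylic (R)-silyloxy alkyne, and the A-ring from 2-iodo-5-methoxyresorcinol. O1 and the 5-OH flank C4a symmetrically, with the 7-OMe para to it, so either hydroxyl may close the ring without phenol protection or regiocontrol. One palladium-catalysed carbonylative alkynylation with amine-relayed 6-endo cyclisation should therefore deliver the whole chromone with the C2' stereocentre (from a kinetically resolved epoxide) already in place. Cross-metathesis and one acid treatment finish the side chain.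

Key step: step 5

Remark: C2' of the target is R (O > C1'H2 > C3'H2). The same spatial arrangement is R in 2, 4, 5 and all later intermediates, and the (R,R)-cobalt–salen catalyst is taken to leave the R epoxide, as is the rule for alkyl-substituted terminal epoxides.

Step 1
Reactants: 1 rac-2-(hex-5-en-1-yl)oxirane (1,2-epoxyoct-7-ene)
Product: 2 (R)-2-(hex-5-en-1-yl)oxirane
Conditions: (R,R)-(salen)Co(III)OAc (0.5 mol%), H2O (0.55 equiv), neat, 0 °C → rt; distillation
Reagents that add atoms: none
Why: Jacobsen hydrolytic kinetic resolution: the (R,R)-catalyst should hydrate the (S)-epoxide selectively at its terminal carbon, so the unreacted (R)-epoxide, separable from the diol by distillation, carries the configuration of the future C2'.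

Step 2
Reactants: 2 (R)-2-(hex-5-en-1-yl)oxirane; 3 lithium acetylide–ethylenediamine complex
Product: 4 (R)-dec-9-en-1-yn-4-ol
Conditions: 3 (1.5 equiv), DMSO, 0 °C → rt; H2O quench
Reagents that add atoms: none
Why: SN2 opening of a terminal epoxide by an acetylide at the unsubstituted carbon, a standard use of this complex in DMSO, leaves the stereocentre untouched and gives the terminal alkyne directly, with no C-silyl group to remove.

Step 3
Reactants: 4 (R)-dec-9-en-1-yn-4-ol
Product: 5 (R)-tert-butyl(dec-9-en-1-yn-4-yloxy)dimethylsilane
Conditions: TBSCl (1.2 equiv), imidazole (2.5 equiv), DMF, 0 °C → rt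
Reagents that add atoms: tert-butyldimethylsilyl chloride, CC(C)(C)[Si](C)(C)Cl
Why: Silylation of a secondary alcohol; the silyl ether blocks O-acylation and the palladium-catalysed cyclocarbonylation that free homopropargylic alcohols undergo under CO, and it should withstand hot secondary amine.

Step 4
Reactants: 6 5-methoxyresorcinol (5-methoxybenzene-1,3-diol)
Product: 7 2-iodo-5-methoxybenzene-1,3-diol
Conditions: I2 (1.0 equiv), NaHCO3 (1.1 equiv), THF/H2O (1:1), 0 °C, dark
Reagents that add atoms: iodine, II
Why: Electrophilic aromatic iodination of a resorcinol under bicarbonate, which is known to favour the carbon between the two hydroxyls; one equivalent of iodine at 0 °C should limit di-iodination.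

Step 5
Reactants: 7 2-iodo-5-methoxybenzene-1,3-diol; 5 (R)-tert-butyl(dec-9-en-1-yn-4-yloxy)dimethylsilane; 8 carbon monoxide
Product: 11 2-[(R)-2-(tert-butyldimethylsilyloxy)oct-7-en-1-yl]-5-hydroxy-7-methoxy-4H-chromen-4-one, via o-hydroxyaryl ynone 9 (not isolated), via diethylamino enaminone 10 (not isolated)
Conditions: PdCl2(dppf) (5 mol%), CO (20 bar), Et2NH (solvent), 7 (1.2 equiv), 120 °C, autoclave, copper-free
Reagents that add atoms: diethylamine, CCNCC (carried only in intermediate 10; released again on ring closure)
Why: Pd(0) inserts into the C–I bond of 7, CO insertion gives the aroyl-palladium(II) species, amine-assisted alkynylation by 5 and reductive elimination give ynone 9, diethylamine adds to the β-carbon of 9 to give enaminone 10, and a flanking phenol then attacks the amino-bearing carbon and expels the amine, so that C4a–C4, C4–C3 and O1–C2 are formed. The closest known reaction type is the carbonylative Sonogashira-type annulation of o-iodophenols with terminal alkynes in a secondary amine, an established chromone synthesis. The pyranone ring is closed through the O1–C2 bond by a 6-endo oxa-Michael addition–elimination on the enaminone (6-endo-dig with respect to the ynone). No stereocentre is created; C2' lies outside the reacting π-system and should be carried through unchanged. The step needs 6-endo (chromone) over 5-exo (aurone) closure, secured by the enaminone relay in neat secondary amine; CO insertion ahead of direct alkynylation, favoured by CO pressure, the electron-rich aryl group and the absence of copper; and alkyne over alkene engagement, secured by the far higher reactivity of the terminal alkyne towards acylpalladium. Regiochemistry is not in question because the two hydroxyls of 7 are related by symmetry, so either closure leaves the other as the 5-OH opposite the 7-OMe.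

Step 6
Reactants: 11 2-[(R)-2-(tert-butyldimethylsilyloxy)oct-7-en-1-yl]-5-hydroxy-7-methoxy-4H-chromen-4-one; 12 tert-butyl acrylate
Product: 13 tert-butyl (2E,8R)-8-(tert-butyldimethylsilyloxy)-9-(5-hydroxy-7-methoxy-4-oxo-4H-chromen-2-yl)non-2-enoate
Conditions: Hoveyda–Grubbs II (5 mol%), 12 (5 equiv), CH2Cl2, 40 °C
Reagents that add atoms: none
Why: Olefin cross-metathesis between a type I terminal alkene and an excess of a type II acrylate should give the E-enoate under thermodynamic control, while the trisubstituted C2=C3 bond of the chromone and the hydrogen-bonded 5-OH stay out of the reaction.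

Step 7
Reactants: 13 tert-butyl (2E,8R)-8-(tert-butyldimethylsilyloxy)-9-(5-hydroxy-7-methoxy-4-oxo-4H-chromen-2-yl)non-2-enoate
Product: 14 penithochromone T = (2E,8R)-8-hydroxy-9-(5-hydroxy-7-methoxy-4-oxo-4H-chromen-2-yl)non-2-enoic acid
Conditions: TFA/CH2Cl2/H2O (10:10:1), 0 °C → rt
Reagents that add atoms: none
Why: Acidolysis: the tert-butyl ester fragments by alkyl–oxygen cleavage and the secondary silyl ether is hydrolysed at silicon, so no bond to C2' is broken and the R configuration is kept; water suppresses trifluoroacetylation of the liberated alcohol.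

Compound list
1 | rac-2-(hex-5-en-1-yl)oxirane (1,2-epoxyoct-7-ene) | C=CCCCCC1CO1 | starting material
2 | (R)-2-(hex-5-en-1-yl)oxirane | C=CCCCC[C@@H]1CO1 | intermediate
3 | lithium acetylide–ethylenediamine complex | [Li+].[C-]#C.NCCN | starting material
4 | (R)-dec-9-en-1-yn-4-ol | C#CC[C@H](O)CCCCC=C | intermediate
5 | (R)-tert-butyl(dec-9-en-1-yn-4-yloxy)dimethylsilane | C#CC[C@H](O[Si](C)(C)C(C)(C)C)CCCCC=C | intermediate
6 | 5-methoxyresorcinol (5-methoxybenzene-1,3-diol) | COc1cc(O)cc(O)c1 | starting material
7 | 2-iodo-5-methoxybenzene-1,3-diol | COc1cc(O)c(I)c(O)c1 | intermediate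
8 | carbon monoxide | [C-]#[O+] | starting material
9 | (R)-5-(tert-butyldimethylsilyloxy)-1-(2,6-dihydroxy-4-methoxyphenyl)undec-10-en-2-yn-1-one (not isolated) | COc1cc(O)c(C(=O)C#CC[C@H](O[Si](C)(C)C(C)(C)C)CCCCC=C)c(O)c1 | intermediate
10 | (R,E)-5-(tert-butyldimethylsilyloxy)-3-(diethylamino)-1-(2,6-dihydroxy-4-methoxyphenyl)undeca-2,10-dien-1-one (not isolated; drawn as E, the geometry is of no consequence) | COc1cc(O)c(C(=O)/C=C(/N(CC)CC)C[C@H](O[Si](C)(C)C(C)(C)C)CCCCC=C)c(O)c1 | intermediate
11 | 2-[(R)-2-(tert-butyldimethylsilyloxy)oct-7-en-1-yl]-5-hydroxy-7-methoxy-4H-chromen-4-one | COc1cc(O)c2c(=O)cc(C[C@H](O[Si](C)(C)C(C)(C)C)CCCCC=C)oc2c1 | intermediate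
12 | tert-butyl acrylate | C=CC(=O)OC(C)(C)C | starting material
13 | tert-butyl (2E,8R)-8-(tert-butyldimethylsilyloxy)-9-(5-hydroxy-7-methoxy-4-oxo-4H-chromen-2-yl)non-2-enoate | COc1cc(O)c2c(=O)cc(C[C@H](O[Si](C)(C)C(C)(C)C)CCCC/C=C/C(=O)OC(C)(C)C)oc2c1 | intermediate
14 | penithochromone T, (2E,8R)-8-hydroxy-9-(5-hydroxy-7-methoxy-4-oxo-4H-chromen-2-yl)non-2-enoic acid | COc1cc(O)c2c(=O)cc(C[C@H](O)CCCC/C=C/C(=O)O)oc2c1 | target

Total step count: 7
Longest linear sequence: 6 steps (steps 1, 2, 3, 5, 6, 7); step 4 is a one-step side branch.

Steps most likely to fail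

Step 5. What may go wrong: interception of the aroyl-palladium by the amine (amide formation), direct CO-free alkynylation leading on to a benzofuran, Heck-type engagement of the terminal alkene, or sluggish oxidative addition into the doubly ortho-substituted, electron-rich C–I bond. The fallback builds the same ynone stepwise without CO and sets out from 7 and 5. Compound 7 is bis-O-allylated (allyl bromide, K2CO3, DMF) to 1,3-bis(allyloxy)-2-iodo-5-methoxybenzene F1, and 5 is formylated (n-BuLi, THF, −78 °C; then DMF) to (R)-5-(tert-butyldimethylsilyloxy)undec-10-en-2-ynal F2. Iodine–magnesium exchange on F1 (i-PrMgCl·LiCl, THF, −20 °C) and 1,2-addition to F2 should give, as both C1 epimers, (5R)-1-[2,6-bis(allyloxy)-4-methoxyphenyl]-5-(tert-butyldimethylsilyloxy)undec-10-en-2-yn-1-ol F3. Oxidation with MnO2 (CH2Cl2) should give (R)-1-[2,6-bis(allyloxy)-4-methoxyphenyl]-5-(tert-butyldimethylsilyloxy)undec-10-en-2-yn-1-one F4. Pd(PPh3)4 (cat.) in Et2NH/THF should then remove both allyl groups, with the amine as allyl acceptor, while the amine adds to the ynone; the liberated phenol closes the ring as in the main route, and the sequence rejoins at 11.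

Step 4. What may go wrong: loss of regiocontrol (iodination next to the methoxy group), over-iodination, or deiodination of the light- and acid-sensitive product on handling. The fallback places the iodine by directed metalation and sets out from 6. Bis-acetalisation (MOMCl, i-Pr2NEt, CH2Cl2) gives 1-methoxy-3,5-bis(methoxymethoxy)benzene F5. Lithiation between the two acetal oxygens (n-BuLi, THF, 0 °C) and quenching with iodine give 2-iodo-5-methoxy-1,3-bis(methoxymethoxy)benzene F6. Brief treatment with HCl in MeOH at rt removes both acetals and returns to the route at 7.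

Step 7. What may go wrong: acid-promoted dehydration across C1'–C2' into conjugation with the chromone, incomplete desilylation, or persistent trifluoroacetylation of the secondary alcohol. The fallback avoids any strong-acid step after the enoate is in place and sets out from 11. Fluoride desilylation (HF·pyridine, THF, 0 °C → rt) gives 5-hydroxy-2-[(R)-2-hydroxyoct-7-en-1-yl]-7-methoxy-4H-chromen-4-one F7. Cross-metathesis of F7 with acrylic acid itself (Hoveyda–Grubbs II, CH2Cl2, 40 °C) should give the E-acid directly and so returns to the route at 14.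

Further compounds
F1 | step 5 | 1,3-bis(allyloxy)-2-iodo-5-methoxybenzene | COc1cc(OCC=C)c(I)c(OCC=C)c1
F2 | step 5 | (R)-5-(tert-butyldimethylsilyloxy)undec-10-en-2-ynal | O=CC#CC[C@H](O[Si](C)(C)C(C)(C)C)CCCCC=C
F3 | step 5 | (5R)-1-[2,6-bis(allyloxy)-4-methoxyphenyl]-5-(tert-butyldimethylsilyloxy)undec-10-en-2-yn-1-ol | COc1cc(OCC=C)c(C(O)C#CC[C@H](O[Si](C)(C)C(C)(C)C)CCCCC=C)c(OCC=C)c1
F4 | step 5 | (R)-1-[2,6-bis(allyloxy)-4-methoxyphenyl]-5-(tert-butyldimethylsilyloxy)undec-10-en-2-yn-1-one | COc1cc(OCC=C)c(C(=O)C#CC[C@H](O[Si](C)(C)C(C)(C)C)CCCCC=C)c(OCC=C)c1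
F5 | step 4 | 1-methoxy-3,5-bis(methoxymethoxy)benzene | COCOc1cc(OC)cc(OCOC)c1
F6 | step 4 | 2-iodo-5-methoxy-1,3-bis(methoxymethoxy)benzene | COCOc1cc(OC)cc(OCOC)c1I
F7 | step 7 | 5-hydroxy-2-[(R)-2-hydroxyoct-7-en-1-yl]-7-methoxy-4H-chromen-4-one | COc1cc(O)c2c(=O)cc(C[C@H](O)CCCCC=C)oc2c1
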